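Readings and results were generated by integration with constants of no real substance, noise included.

The question is which species holds most of the substrate after 2.5 d in summer and in noon. The hunch sent with it, that noon's larger charge of coupling partner lets side product overtake substrate, can be tested with one number.

| setting | alder | oak | cedar | summer | noon |
|---|---|---|---|---|---|
| substrate | 0.10 M | 0.10 M | 0.10 M | 0.10 M | 0.10 M |
| coupling partner | 0.19 M | 0.26 M | 0.31 M | 0.200 M | 0.400 M |
| remark | run made earlier | run made earlier | run made earlier |  |  |
| time |  |  |  | 2.5 d | 2.5 d |

| run | time / d | substrate / % | side product / % | other mono adduct / % | first product / % |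
|---|---|---|---|---|---|
| alder | 0.625 | 82 | 0 | 4 | 14 |
| alder | 1.25 | 73 | 6 | 6 | 20 |
| alder | 2.08 | 62 | 11 | 7 | 16 |
| alder | 2.50 | 59 | 14 | 9 | 17 |
| oak | 0.333 | 88 | 0 | 2 | 8 |
| oak | 0.833 | 75 | 7 | 4 | 15 |
| oak | 1.67 | 62 | 13 | 8 | 19 |
| oak | 2.50 | 50 | 20 | 11 | 19 |
| cedar | 0.625 | 72 | 2 | 5 | 17 |
| cedar | 1.25 | 61 | 10 | 7 | 19 |
| cedar | 2.08 | 51 | 19 | 13 | 19 |
| cedar | 2.50 | 44 | 26 | 15 | 17 |

(scatter of a reading: 1.5 percentage points)

* which of these there is most of at the end, counted by the substrate in it, summer (other mono adduct / side product / first product / substrate)
* which of these there is most of at the end, counted by the substrate in it, noon (other mono adduct / side product / first product / substrate)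
* amount of the one of these that there is most of at the end, in percent of the substrate charged, summer
* amount of the one of these that there is most of at the end, in percent of the substrate charged, noon



That number is the charge constant: the natural logarithm of charged over remaining substrate, divided by the charged [coupling partner] and by the time, a pseudo-first-order slope per molar of partner. The cedar run reads 1.70 /M/d at 0.625 d but 1.06 /M/d at 2.50 d, so substrate goes more slowly late than early. The alder run ends at 1.11 /M/d, slightly above cedar.

Alder's value puts summer's substrate at 57.4 %, more than the 42.6 % shared by everything else. Cedar's value puts noon's substrate at 34.7 %. First product and other mono adduct together end cedar at 32.0 %; if noon holds the same, its side product is 33.3 %. Noon's substrate then leads by 1.4 percentage points, about the scatter of 1.5 points. But the constant falls with time in the cedar run, and a lower value for noon means more substrate and less of the rest, so the reckoning here commits to substrate in both flasks.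

The forecast also names substrate in both, at 58 % and 35.5 %, each a little above the figures here, and calls noon “a close race; substrate is narrowly ahead”. The flasks give substrate 58.0 % in summer and 40.2 % in noon, where side product stands at 29.6 %.

    substrate + coupling partner → first product + by-product (k = 9.17 × 10⁻⁴ /M/min)
    substrate + coupling partner → other mono adduct + by-product (k = 2.61 × 10⁻⁴ /M/min)
    coupling partner + first product → double product + by-product (k = 2.12 × 10⁻⁵ /M/min)
    coupling partner + other mono adduct → double product + by-product (k = 9.72 × 10⁻⁵ /M/min)
    first product + by-product → side product (k = 0.0154 /M/min)
    2 coupling partner → homo dimer (k = 5.72 × 10⁻⁴ /M/min)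

Noon's charge constant comes to 0.912 /M/d, below both summer's 1.09 /M/d and the 1.06 /M/d read from cedar. The difference in charged coupling partner is the main reason for the gap between the two flasks: noon's substrate stands at 40.2 % against 58.0 % in summer, a gap of 18 points. The summer flask read at 10 d has a charge constant of 0.574 /M/d, and its side product has passed substrate, 49.0 % against 31.7 %.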